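(The numbers in the tables stem from a simulated flask for substances that don't exist; scatter was added.)

The constant I read first is the turnover of Monday's run. Target made, with each side product counted back as one target, comes to 0.0633 min⁻¹ of the substrate charge per minute at 0.83 M of reagent. Friday's run, with less reagent, gives 0.0320 min⁻¹, so I scale this reading with reagent.

| flask | substrate | reagent | base | remark | time |
|---|---|---|---|---|---|
| Friday's | 0.32 M | 0.39 M | 0.090 M | run made earlier |  |
| Thursday's | 0.40 M | 0.39 M | 0.090 M | run made earlier |  |
| Sunday's | 0.62 M | 0.39 M | 0.090 M | run made earlier |  |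
| Monday's | 0.30 M | 0.83 M | 0.090 M | run made earlier |  |
| west | 0.60 M | 1.20 M | 0.0900 M |  | 2.0 min |
| north-east | 0.30 M | 0.390 M | 0.0900 M |  | 2.0 min |
| north | 0.60 M | 0.390 M | 0.0900 M |  | 2.0 min |
| east | 0.30 M | 1.20 M | 0.0900 M |  | 2.0 min |

| run | time / s | target / % | side product / % |
|---|---|---|---|
| Friday's | 25.0 | 2.0 | 0.1 |
| Friday's | 50.0 | 1.9 | 1.8 |
| Friday's | 80.0 | 2.5 | 3.7 |
| Friday's | 90.0 | 2.4 | 4.6 |
| Friday's | 120 | 3.0 | 6.8 |
| Thursday's | 10.0 | 0.6 | 0 |
| Thursday's | 30.0 | 1.0 | 0.7 |
| Thursday's | 60.0 | 1.8 | 2.5 |
| Thursday's | 80.0 | 1.6 | 4.2 |
| Thursday's | 120 | 2.5 | 7.4 |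
| Sunday's | 10.0 | 0.6 | 0 |
| Sunday's | 30.0 | 1.2 | 1.1 |
| Sunday's | 60.0 | 1.9 | 3.5 |
| Sunday's | 80.0 | 1.4 | 5.4 |
| Sunday's | 120 | 1.5 | 8.8 |
| Monday's | 10.0 | 1.3 | 0 |
| Monday's | 20.0 | 2.1 | 0.1 |
| Monday's | 30.0 | 2.9 | 1.1 |
| Monday's | 60.0 | 4.1 | 4.2 |
| Monday's | 120 | 6.0 | 13.3 |

(readings scatter by 0.3 percentage points)

- percent here means substrate units held: one side product counts as two
- candidate steps: substrate + reagent + by-product -> target + 2 by-product; substrate + reagent -> target + by-product; base + by-product <-> salt; substrate + target -> side product

- ranking by share of target in all that became target or side product, from high to low, at 2.0 min (west / north-east / north / east)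
- the share of target in all that became target or side product of the flask you put first, at 2.0 min
- the share of target in all that became target or side product of the flask you put last, at 2.0 min

I treat the binding of by-product to base as instantaneous, so each target made costs one base. Dividing the base-to-substrate ratio by the scaled turnover gives the buffer time, an induction period: 1.64 min for west, against 3.28 min for east, 5.05 min for north and 10.1 min for north-east. West alone comes in under the 2.0 min asked. Monday's run made 12.7%, less than its base ratio of 30.0%, so Monday's readings stop short of the break.

West therefore has two extreme versions. I hold target at Monday's level scaled to west, 4.34% of the charge, so at the break side product holds 21.3%. If west stood still there, its share would be 16.9%. If the remaining substrate became target at once, it would be 78.7%. The real flask lies between, since side product keeps forming during any burst. East's nearest run, Monday's, reads 31.1%, which lies between the two versions, so they do not place west against east. I commit to west first as a bet on a quick burst in the 0.360 min after its break, a stretch that Monday's readings do not reach.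

The forecast gives east > north-east > west > north, with 33% first and 17% last, and says of west “so west could jump higher”. It puts east first where I put west.

The flasks give west > east > north-east > north, from 77.0% down to 15.4%.

    substrate + reagent + by-product → target + 2 by-product (k = 2.90 L² mol⁻² s⁻¹)
    substrate + reagent → target + by-product (k = 0.00140 L mol⁻¹ s⁻¹)
    base + by-product ⇌ salt, settled at all times (K = 78000 L mol⁻¹)
    substrate + target → side product (k = 0.0520 L mol⁻¹ s⁻¹)

West ends at 77.0%, below my upper version, with side product at 23.0%; its base falls from 37.9% at 1.00 min to 0% at 2.00 min, which brackets the buffer time of 1.64 min. The neighbour, west with 1.5 M of substrate, has a buffer time of 0.656 min, shorter than west's, but holds 0.800 equiv of reagent. Target made then stops at that fraction, and the unmatched substrate takes target with it, giving 60.0%. The neighbour stores 60.4%, with reagent at 0%.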